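The benzylic CH2 is C1, the cyclohexene ring is C2–C7, the chain runs C8–C14 and C15 is the isopropenyl carbon. The ring is disconnected at its C3=C4 alkene and at C5–C6, which excises C4–C5 as a vinyl linchpin. The feature exploited is that C6 (CHBr, first a carbinol) is homoallylic to the trisubstituted C3=C4 bond, the retron of a transposing allylboration. In one operation a C3 tosylhydrazone is coupled with vinylboroxine. The 1,2-boronate shift makes the C3–C4 bond and the tertiary allylboronic acid attacks the tethered C6 aldehyde through C5, giving ring, alkene and C6 alcohol. The acyclic precursor, set at C2/C7 by Ireland–Claisen rearrangement, carries the epoxidised chain.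

Key step: step 19

Assumption: in step 8 the (R,R)-configured boron controller is taken to favour acid 12 with the (2S,7S) configuration; should the sense be opposite, its (S,S) antipode is used without other change.

Step 1
Reactants: 1 methyl 3-formyl-4-hydroxybenzoate
Product: 2 methyl 3-formyl-4-(triisopropylsilyloxy)benzoate
Conditions: i-Pr3SiCl, imidazole, DMF, rt
Reagents that add atoms: chlorotriisopropylsilane, CC(C)[Si](Cl)(C(C)C)C(C)C
Why: Imidazole-promoted O-silylation of the phenol; the bulky silyl ether is chosen to survive the basic and organometallic steps and to be removed last under buffered fluoride.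

Step 2
Reactants: 2 methyl 3-formyl-4-(triisopropylsilyloxy)benzoate; 3 benzyl (triphenylphosphoranylidene)acetate
Product: 4 benzyl (E)-3-[5-(methoxycarbonyl)-2-(triisopropylsilyloxy)phenyl]prop-2-enoate
Conditions: toluene, 80 °C
Reagents that add atoms: none
Why: Wittig olefination with a stabilised ylide should give the (E)-cinnamate, whose geometry is irrelevant because the alkene is saturated next.

Step 3
Reactants: 4 benzyl (E)-3-[5-(methoxycarbonyl)-2-(triisopropylsilyloxy)phenyl]prop-2-enoate
Product: 5 3-[5-(methoxycarbonyl)-2-(triisopropylsilyloxy)phenyl]propanoic acid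
Conditions: H2 (1 atm), Pd/C, EtOAc, rt
Reagents that add atoms: none
Why: Heterogeneous hydrogenation saturates the alkene and hydrogenolyses the benzyl ester in one operation while the methyl ester and the aryl silyl ether are untouched.

Step 4
Reactants: 6 3-methylbut-2-en-1-yl acetate
Product: 7 (E)-4-hydroxy-3-methylbut-2-en-1-yl acetate
Conditions: SeO2 (cat.), t-BuOOH, CH2Cl2, rt
Reagents that add atoms: tert-butyl hydroperoxide, CC(C)(C)OO
Why: Riley-type allylic oxidation hydroxylates the (E)-methyl group of the trisubstituted alkene selectively, which fixes the E geometry needed for the later chair transition state.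

Step 5
Reactants: 7 (E)-4-hydroxy-3-methylbut-2-en-1-yl acetate
Product: 8 (E)-3-methyl-4-(triethylsilyloxy)but-2-en-1-yl acetate
Conditions: Et3SiCl, imidazole, CH2Cl2, 0 °C
Reagents that add atoms: chlorotriethylsilane, CC[Si](Cl)(CC)CC
Why: Standard silylation of the primary allylic alcohol; the triethylsilyl ether is the most acid-labile silyl group of the route and can be removed first.

Step 6
Reactants: 8 (E)-3-methyl-4-(triethylsilyloxy)but-2-en-1-yl acetate
Product: 9 (E)-3-methyl-4-(triethylsilyloxy)but-2-en-1-ol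
Conditions: K2CO3 (cat.), MeOH, 0 °C
Reagents that add atoms: none
Why: Mild transesterification removes the acetate, the triethylsilyl ether being stable to cold methanolic carbonate.

Step 7
Reactants: 5 3-[5-(methoxycarbonyl)-2-(triisopropylsilyloxy)phenyl]propanoic acid; 9 (E)-3-methyl-4-(triethylsilyloxy)but-2-en-1-ol
Product: 10 (E)-3-methyl-4-(triethylsilyloxy)but-2-en-1-yl 3-[5-(methoxycarbonyl)-2-(triisopropylsilyloxy)phenyl]propanoate
Conditions: EDC·HCl, DMAP, CH2Cl2, rt
Reagents that add atoms: none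
Why: Steglich-type carbodiimide esterification of an unhindered primary allylic alcohol.

Step 8
Reactants: 10 (E)-3-methyl-4-(triethylsilyloxy)but-2-en-1-yl 3-[5-(methoxycarbonyl)-2-(triisopropylsilyloxy)phenyl]propanoate
Product: 12 (2S,3S)-2-{[5-(methoxycarbonyl)-2-(triisopropylsilyloxy)phenyl]methyl}-3-methyl-3-[(triethylsilyloxy)methyl]pent-4-enoic acid, via boron ketene acetal 11 (not isolated)
Conditions: (4R,5R)-2-bromo-1,3-bis{[3,5-bis(trifluoromethyl)phenyl]sulfonyl}-4,5-diphenyl-1,3,2-diazaborolidine (1.2 equiv), Et3N, toluene–hexane, −78 °C then −20 °C; aqueous work-up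
Reagents that add atoms: none
Why: Enantioselective boron-enolate Ireland–Claisen rearrangement: soft enolisation should give the E(O) ketene acetal (benzyl cis to the allyloxy oxygen), and a chair transition state with the (E)-allyl unit (CH2OSiEt3 equatorial, CH3 axial) sets C2 and the quaternary C7 in the required relative sense while the C2-symmetric sulfonamide ligand selects the enantiotopic face.

Step 9
Reactants: 13 pent-4-ynoic acid
Product: 14 N-methoxy-N-methylpent-4-ynamide
Conditions: MeNHOMe·HCl, EDC·HCl, N-methylmorpholine, CH2Cl2, 0 °C to rt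
Reagents that add atoms: N,O-dimethylhydroxylamine hydrochloride, CNOC.Cl
Why: Carbodiimide amide coupling to the Weinreb amide.

Step 10
Reactants: 14 N-methoxy-N-methylpent-4-ynamide; 15 prop-1-en-2-ylmagnesium bromide
Product: 16 2-methylhept-1-en-6-yn-3-one
Conditions: THF, −20 to 0 °C (2.2 equiv of 15); inverse quench into cold 1 M HCl
Reagents that add atoms: none
Why: Weinreb ketone synthesis, in which the chelated tetrahedral intermediate prevents over-addition, one equivalent of Grignard reagent is spent on the alkyne C–H and the cold acidic quench keeps the liberated amine from adding to the enone.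

Step 11
Reactants: 16 2-methylhept-1-en-6-yn-3-one
Product: 17 (3S)-2-methylhept-1-en-6-yn-3-ol
Conditions: (R)-2-methyl-CBS-oxazaborolidine (20 mol %), catecholborane, toluene, −78 °C
Reagents that add atoms: none
Why: Corey–Bakshi–Shibata reduction with the isopropenyl group as the large substituent, so that the (R)-catalyst should give the (S)-allylic alcohol (C14), and catecholborane at low temperature leaves alkyne and alkene alone.

Step 12
Reactants: 17 (3S)-2-methylhept-1-en-6-yn-3-ol
Product: 18 (3S)-3-(tert-butyldimethylsilyloxy)-2-methylhept-1-en-6-yne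
Conditions: t-BuMe2SiCl, imidazole, DMF, rt
Reagents that add atoms: tert-butyl(chloro)dimethylsilane, CC(C)(C)[Si](C)(C)Cl
Why: Routine silylation of the secondary allylic alcohol.

Step 13
Reactants: 18 (3S)-3-(tert-butyldimethylsilyloxy)-2-methylhept-1-en-6-yne
Product: 19 (3S,6E)-3-(tert-butyldimethylsilyloxy)-7-iodo-2,6-dimethylhepta-1,6-diene
Conditions: Me3Al, Cp2ZrCl2, CH2Cl2, 0 °C to rt; then I2, THF, −30 °C
Reagents that add atoms: trimethylaluminium, C[Al](C)C; iodine, II
Why: Negishi zirconium-catalysed carboalumination adds CH3 and Al syn across the terminal alkyne with Al at the terminus, and iodinolysis with retention gives the (E)-trisubstituted vinyl iodide.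

Step 14
Reactants: 12 (2S,3S)-2-{[5-(methoxycarbonyl)-2-(triisopropylsilyloxy)phenyl]methyl}-3-methyl-3-[(triethylsilyloxy)methyl]pent-4-enoic acid; 19 (3S,6E)-3-(tert-butyldimethylsilyloxy)-7-iodo-2,6-dimethylhepta-1,6-diene
Product: 21 (2S,3S,6E,10S)-10-(tert-butyldimethylsilyloxy)-2-{[5-(methoxycarbonyl)-2-(triisopropylsilyloxy)phenyl]methyl}-3,7,11-trimethyl-3-[(triethylsilyloxy)methyl]dodeca-6,11-dienoic acid, via B-alkyl-9-BBN borane 20 (not isolated)
Conditions: 9-BBN (2.5 equiv), THF, rt; then 19, PdCl2(dppf) (5 mol %), AsPh3, Cs2CO3, DMF–H2O, rt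
Reagents that add atoms: none
Why: Anti-Markovnikov hydroboration of the only alkene of 12 followed by B-alkyl Suzuki–Miyaura coupling forms the C9–C10 bond with retention of the (E)-vinyl iodide geometry.

Step 15
Reactants: 21 (2S,3S,6E,10S)-10-(tert-butyldimethylsilyloxy)-2-{[5-(methoxycarbonyl)-2-(triisopropylsilyloxy)phenyl]methyl}-3,7,11-trimethyl-3-[(triethylsilyloxy)methyl]dodeca-6,11-dienoic acid
Product: 24 methyl 3-[(2S,3S,6E,10S)-2-acetyl-10-(tert-butyldimethylsilyloxy)-3-(hydroxymethyl)-3,7,11-trimethyldodeca-6,11-dien-1-yl]-4-(triisopropylsilyloxy)benzoate, via acid chloride 22 (not isolated), via triethylsilyl-protected ketone 23 (not isolated)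
Conditions: 1-chloro-N,N,2-trimethylprop-1-en-1-amine, CH2Cl2, 0 °C; then Me2CuLi, Et2O, −78 °C; then AcOH–THF–H2O (3:1:1), rt
Reagents that add atoms: lithium dimethylcuprate, [Li+].C[Cu-]C
Why: Neutral acid chloride formation, ketone synthesis with the Gilman cuprate (no reaction with esters or alkenes at −78 °C and no epimerisation at C2), then selective acidolysis of the primary triethylsilyl ether in the presence of the secondary tert-butyldimethylsilyl and aryl triisopropylsilyl ethers.

Step 16
Reactants: 24 methyl 3-[(2S,3S,6E,10S)-2-acetyl-10-(tert-butyldimethylsilyloxy)-3-(hydroxymethyl)-3,7,11-trimethyldodeca-6,11-dien-1-yl]-4-(triisopropylsilyloxy)benzoate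
Product: 25 epoxy hydroxy ketone (24 with a (6S,7S)-6,7-epoxide in place of the 6E alkene; C10 and C11 in the global locants)
Conditions: L-fructose-derived Shi ketone (30 mol %), KHSO5, K2CO3, Bu4NHSO4, MeCN–CH2(OMe)2–aq. Na2B4O7 buffer, 0 °C
Reagents that add atoms: potassium peroxymonosulfate, [K+].[O-]S(=O)(=O)OO
Why: Shi asymmetric epoxidation is selective for the electron-rich trisubstituted C10=C11 alkene over the allylic-oxygenated isopropenyl group, and the L-fructose-derived ketone should give the (10S,11S)-epoxide by reagent control.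

Step 17
Reactants: 25 epoxy hydroxy ketone
Product: 26 N-tosylhydrazone of 25 (C=N at C3)
Conditions: TsNHNH2, MeOH, 40 °C
Reagents that add atoms: 4-methylbenzenesulfonohydrazide, Cc1ccc(cc1)S(=O)(=O)NN
Why: Condensation of the methyl ketone with tosylhydrazide in neutral methanol, which leaves the epoxide intact and masks the ketone before the aldehyde is unveiled.

Step 18
Reactants: 26 N-tosylhydrazone of 25
Product: 27 aldehyde tosylhydrazone (CH2OH on C7 oxidised to CHO, C6)
Conditions: Pr4N[RuO4] (5 mol %), N-methylmorpholine N-oxide, 4 Å molecular sieves, CH2Cl2, rt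
Reagents that add atoms: none
Why: Ley–Griffith oxidation converts the neopentyl primary alcohol into the non-enolisable aldehyde under neutral conditions that spare epoxide, hydrazone and alkenes.

Step 19
Reactants: 27 aldehyde tosylhydrazone; 28 2,4,6-trivinylcyclotriboroxane–pyridine complex
Product: 31 cyclohexenol (global 2R,6R,7S,10S,11S,14S; ring C2–C7 closed; C3=C4 alkene; C6–OH trans to the C7 methyl), via diazoalkane 29 (not isolated), via tertiary allylboronic acid 30 (not isolated)
Conditions: K2CO3 (3 equiv), 1,4-dioxane (0.01 M), 110 °C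
Reagents that add atoms: none
Why: Base-induced Bamford–Stevens fragmentation of the tosylhydrazone gives diazoalkane 29, which adds to the vinylboron species; 1,2-migration of the vinyl group from boron to C3 with loss of N2 forms the C3–C4 bond and the tertiary allylboronic acid 30, which allylborates the tethered C6 aldehyde through its γ-carbon C5 with allylic transposition, so that the C5–C6 bond, the C3=C4 alkene and the C6 carbinol appear together. The closest known reaction types are the metal-free reductive coupling of N-tosylhydrazones with alkenylboronic acids, its carbocyclising variants with tethered electrophiles, and the diazoalkane/vinylboronic acid/aldehyde synthesis of homoallylic alcohols. The cyclohexene is closed by 6-exo-trig addition to the aldehyde through a bicyclic boat Zimmerman–Traxler transition state in which the B–O unit bridges C3 and C6, the alternative attack through C3 being excluded because it would need a four-membered ring. The new C6 stereocentre is controlled by C2 and C7: the B–O bridge should lie on the ring face that carries H-2 and the C8 chain, away from the benzyl and methyl groups, which places the hydroxyl trans to the C7 methyl, while the transient C3–B centre is lost on transposition and its epimers can interconvert by 1,3-borotropic shift. The step needs boron capture of the diazoalkane to outrun 1,2-hydride shift and ring closure to outrun protodeboronation or intermolecular allylation, which excess boroxine, the intramolecular aldehyde and high dilution should secure.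

Step 20
Reactants: 31 cyclohexenol
Product: 32 bromohydrin (global 2R,6R,7S,10R,11S,14S; C10–Br and tertiary C11–OH)
Conditions: Li2NiBr4, THF, 0 °C to rt
Reagents that add atoms: dilithium tetrabromonickelate, [Li+].[Li+].Br[Ni-2](Br)(Br)Br
Why: Soft nucleophilic bromide opens the trisubstituted epoxide by SN2 at the less substituted C10 with inversion, giving the (10R)-bromide and leaving the C11–O bond, hence the (11S) tertiary alcohol, untouched.

Step 21
Reactants: 32 bromohydrin
Product: 33 dibromide (global 2R,6S,7S,10R,11S,14S; C6–Br cis to the C7 methyl)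
Conditions: CBr4, P(n-C8H17)3, pyridine, toluene, 60 °C
Reagents that add atoms: tetrabromomethane, BrC(Br)(Br)Br
Why: Appel-type substitution in which the oxyphosphonium salt of the secondary C6 alcohol is displaced by bromide with inversion, converting the alcohol trans to the C7 methyl into the (6S)-bromide cis to it, the tertiary C11 alcohol being unreactive.

Step 22
Reactants: 33 dibromide
Product: 34 benzoic acid (33 with CO2H in place of CO2CH3)
Conditions: Me3SnOH, 1,2-dichloroethane, 80 °C; 0.1 M HCl work-up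
Reagents that add atoms: trimethyltin hydroxide, C[Sn](C)(C)O
Why: Trimethyltin hydroxide cleaves the methyl ester under nearly neutral conditions, which avoids epoxide re-formation from the bromohydrin and loss of the aryl silyl ether.

Step 23
Reactants: 34 benzoic acid
Product: 35 seco acid (C14–OH free; aryl silyl ether retained)
Conditions: HF·pyridine, pyridine, THF, 0 °C to rt
Reagents that add atoms: none
Why: Acidic fluoride removes the secondary alkyl silyl ether selectively, aryl triisopropylsilyl ethers being much slower to cleave under non-basic conditions.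

Step 24
Reactants: 35 seco acid
Product: 36 macrolactone (target with the phenol as its triisopropylsilyl ether)
Conditions: 2-methyl-6-nitrobenzoic anhydride, DMAP, Et3N, CH2Cl2 (1 mM), rt, slow addition
Reagents that add atoms: none
Why: Shiina macrolactonisation through the mixed anhydride at high dilution closes the 15-membered lactone at the only acylable hydroxyl (secondary C14–OH) with retention at C14.

Step 25
Reactants: 36 macrolactone
Product: 37 CNP0213075.1
Conditions: Bu4NF, AcOH, THF, 0 °C
Reagents that add atoms: none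
Why: Fluoride cleaves the aryl silyl ether rapidly, and acetic acid buffering keeps the bromohydrin from closing to the epoxide.

Compound list
1 | methyl 3-formyl-4-hydroxybenzoate | COC(=O)c1ccc(O)c(C=O)c1 | starting material
2 | methyl 3-formyl-4-(triisopropylsilyloxy)benzoate | COC(=O)c1ccc(O[Si](C(C)C)(C(C)C)C(C)C)c(C=O)c1 | intermediate
3 | benzyl (triphenylphosphoranylidene)acetate | O=C(OCc1ccccc1)C=P(c1ccccc1)(c1ccccc1)c1ccccc1 | starting material
4 | benzyl (E)-3-[5-(methoxycarbonyl)-2-(triisopropylsilyloxy)phenyl]prop-2-enoate | COC(=O)c1ccc(O[Si](C(C)C)(C(C)C)C(C)C)c(/C=C/C(=O)OCc2ccccc2)c1 | intermediate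
5 | 3-[5-(methoxycarbonyl)-2-(triisopropylsilyloxy)phenyl]propanoic acid | COC(=O)c1ccc(O[Si](C(C)C)(C(C)C)C(C)C)c(CCC(=O)O)c1 | intermediate
6 | 3-methylbut-2-en-1-yl acetate (prenyl acetate) | CC(C)=CCOC(C)=O | starting material
7 | (E)-4-hydroxy-3-methylbut-2-en-1-yl acetate | CC(=O)OC/C=C(\C)CO | intermediate
8 | (E)-3-methyl-4-(triethylsilyloxy)but-2-en-1-yl acetate | CC(=O)OC/C=C(\C)CO[Si](CC)(CC)CC | intermediate
9 | (E)-3-methyl-4-(triethylsilyloxy)but-2-en-1-ol | OC/C=C(\C)CO[Si](CC)(CC)CC | intermediate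
10 | (E)-3-methyl-4-(triethylsilyloxy)but-2-en-1-yl 3-[5-(methoxycarbonyl)-2-(triisopropylsilyloxy)phenyl]propanoate | COC(=O)c1ccc(O[Si](C(C)C)(C(C)C)C(C)C)c(CCC(=O)OC/C=C(\C)CO[Si](CC)(CC)CC)c1 | intermediate
11 | boron ketene acetal of 10 (E(O) geometry; boron held in the (4R,5R)-bis-sulfonyl-diphenyl-diazaborolidine ring) | COC(=O)c1ccc(O[Si](C(C)C)(C(C)C)C(C)C)c(C/C=C(\OC/C=C(\C)CO[Si](CC)(CC)CC)OB2N(S(=O)(=O)c3cc(cc(c3)C(F)(F)F)C(F)(F)F)[C@H](c3ccccc3)[C@@H](c3ccccc3)N2S(=O)(=O)c2cc(cc(c2)C(F)(F)F)C(F)(F)F)c1 | intermediate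
12 | (2S,3S)-2-{[5-(methoxycarbonyl)-2-(triisopropylsilyloxy)phenyl]methyl}-3-methyl-3-[(triethylsilyloxy)methyl]pent-4-enoic acid | C=C[C@@](CO[Si](CC)(CC)CC)(C)[C@H](Cc1cc(ccc1O[Si](C(C)C)(C(C)C)C(C)C)C(=O)OC)C(=O)O | intermediate
13 | pent-4-ynoic acid | C#CCCC(=O)O | starting material
14 | N-methoxy-N-methylpent-4-ynamide | C#CCCC(=O)N(C)OC | intermediate
15 | prop-1-en-2-ylmagnesium bromide | C=C(C)[Mg]Br | starting material
16 | 2-methylhept-1-en-6-yn-3-one | C=C(C)C(=O)CCC#C | intermediate
17 | (3S)-2-methylhept-1-en-6-yn-3-ol | C=C(C)[C@@H](O)CCC#C | intermediate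
18 | (3S)-3-(tert-butyldimethylsilyloxy)-2-methylhept-1-en-6-yne | C=C(C)[C@@H](O[Si](C)(C)C(C)(C)C)CCC#C | intermediate
19 | (3S,6E)-3-(tert-butyldimethylsilyloxy)-7-iodo-2,6-dimethylhepta-1,6-diene | C=C(C)[C@@H](O[Si](C)(C)C(C)(C)C)CC/C(C)=C/I | intermediate
20 | B-alkyl-9-BBN borane from 12 (terminal carbon of the former vinyl group on boron; carboxyl as its 9-BBN borinate) | B1(C2CCCC1CCC2)CC[C@@](CO[Si](CC)(CC)CC)(C)[C@H](Cc1cc(ccc1O[Si](C(C)C)(C(C)C)C(C)C)C(=O)OC)C(=O)OB1C2CCCC1CCC2 | intermediate
21 | (2S,3S,6E,10S)-10-(tert-butyldimethylsilyloxy)-2-{[5-(methoxycarbonyl)-2-(triisopropylsilyloxy)phenyl]methyl}-3,7,11-trimethyl-3-[(triethylsilyloxy)methyl]dodeca-6,11-dienoic acid | C=C(C)[C@@H](O[Si](C)(C)C(C)(C)C)CC/C(C)=C/CC[C@@](CO[Si](CC)(CC)CC)(C)[C@H](Cc1cc(ccc1O[Si](C(C)C)(C(C)C)C(C)C)C(=O)OC)C(=O)O | intermediate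
22 | acid chloride of 21 | C=C(C)[C@@H](O[Si](C)(C)C(C)(C)C)CC/C(C)=C/CC[C@@](CO[Si](CC)(CC)CC)(C)[C@H](Cc1cc(ccc1O[Si](C(C)C)(C(C)C)C(C)C)C(=O)OC)C(=O)Cl | intermediate
23 | triethylsilyl-protected methyl ketone (COCH3 in place of COCl of 22) | C=C(C)[C@@H](O[Si](C)(C)C(C)(C)C)CC/C(C)=C/CC[C@@](CO[Si](CC)(CC)CC)(C)[C@H](Cc1cc(ccc1O[Si](C(C)C)(C(C)C)C(C)C)C(=O)OC)C(C)=O | intermediate
24 | methyl 3-[(2S,3S,6E,10S)-2-acetyl-10-(tert-butyldimethylsilyloxy)-3-(hydroxymethyl)-3,7,11-trimethyldodeca-6,11-dien-1-yl]-4-(triisopropylsilyloxy)benzoate | C=C(C)[C@@H](O[Si](C)(C)C(C)(C)C)CC/C(C)=C/CC[C@@](CO)(C)[C@H](Cc1cc(ccc1O[Si](C(C)C)(C(C)C)C(C)C)C(=O)OC)C(C)=O | intermediate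
25 | epoxy hydroxy ketone: 24 with a (6S,7S)-6,7-epoxide (global 10S,11S) | C=C(C)[C@@H](O[Si](C)(C)C(C)(C)C)CC[C@]1(C)O[C@H]1CC[C@@](CO)(C)[C@H](Cc2cc(ccc2O[Si](C(C)C)(C(C)C)C(C)C)C(=O)OC)C(C)=O | intermediate
26 | N-tosylhydrazone of 25 (C=N at C3) | C=C(C)[C@@H](O[Si](C)(C)C(C)(C)C)CC[C@]1(C)O[C@H]1CC[C@@](CO)(C)[C@H](Cc2cc(ccc2O[Si](C(C)C)(C(C)C)C(C)C)C(=O)OC)C(C)=NNS(=O)(=O)c2ccc(C)cc2 | intermediate
27 | aldehyde tosylhydrazone (C6 = CHO on the quaternary C7) | C=C(C)[C@@H](O[Si](C)(C)C(C)(C)C)CC[C@]1(C)O[C@H]1CC[C@@](C=O)(C)[C@H](Cc2cc(ccc2O[Si](C(C)C)(C(C)C)C(C)C)C(=O)OC)C(C)=NNS(=O)(=O)c2ccc(C)cc2 | intermediate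
28 | 2,4,6-trivinylcyclotriboroxane–pyridine complex | C=CB1OB(C=C)OB(C=C)O1.c1ccncc1 | starting material
29 | diazoalkane (C3=N2 in place of the hydrazone of 27) | C=C(C)[C@@H](O[Si](C)(C)C(C)(C)C)CC[C@]1(C)O[C@H]1CC[C@@](C=O)(C)[C@H](Cc2cc(ccc2O[Si](C(C)C)(C(C)C)C(C)C)C(=O)OC)C(C)=[N+]=[N-] | intermediate
30 | tertiary allylboronic acid (C3 bears CH3, vinyl and B(OH)2; C3 epimers) | C=C(C)[C@@H](O[Si](C)(C)C(C)(C)C)CC[C@]1(C)O[C@H]1CC[C@@](C=O)(C)[C@H](Cc2cc(ccc2O[Si](C(C)C)(C(C)C)C(C)C)C(=O)OC)C(C)(C=C)B(O)O | intermediate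
31 | cyclohexenol (global 2R,6R,7S,10S,11S,14S; C6–OH trans to C7–CH3; 10,11-epoxide; C14–OSi(t-Bu)Me2; aryl methyl ester and aryl OSi(i-Pr)3) | C=C(C)[C@@H](O[Si](C)(C)C(C)(C)C)CC[C@]1(C)O[C@H]1CC[C@@]2(C)[C@H](Cc3cc(ccc3O[Si](C(C)C)(C(C)C)C(C)C)C(=O)OC)C(C)=CC[C@H]2O | intermediate
32 | bromohydrin (global 2R,6R,7S,10R,11S,14S) | C=C(C)[C@@H](O[Si](C)(C)C(C)(C)C)CC[C@](C)(O)[C@H](Br)CC[C@@]2(C)[C@H](Cc3cc(ccc3O[Si](C(C)C)(C(C)C)C(C)C)C(=O)OC)C(C)=CC[C@H]2O | intermediate
33 | dibromide (global 2R,6S,7S,10R,11S,14S) | C=C(C)[C@@H](O[Si](C)(C)C(C)(C)C)CC[C@](C)(O)[C@H](Br)CC[C@@]2(C)[C@H](Cc3cc(ccc3O[Si](C(C)C)(C(C)C)C(C)C)C(=O)OC)C(C)=CC[C@@H]2Br | intermediate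
34 | benzoic acid from 33 | C=C(C)[C@@H](O[Si](C)(C)C(C)(C)C)CC[C@](C)(O)[C@H](Br)CC[C@@]2(C)[C@H](Cc3cc(ccc3O[Si](C(C)C)(C(C)C)C(C)C)C(=O)O)C(C)=CC[C@@H]2Br | intermediate
35 | seco acid (free C14–OH and CO2H) | C=C(C)[C@@H](O)CC[C@](C)(O)[C@H](Br)CC[C@@]2(C)[C@H](Cc3cc(ccc3O[Si](C(C)C)(C(C)C)C(C)C)C(=O)O)C(C)=CC[C@@H]2Br | intermediate
36 | macrolactone, phenol as triisopropylsilyl ether | C=C(C)[C@@H]1CC[C@](C)(O)[C@H](Br)CC[C@@]2(C)[C@H](Cc3cc(ccc3O[Si](C(C)C)(C(C)C)C(C)C)C(=O)O1)C(C)=CC[C@@H]2Br | intermediate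
37 | CNP0213075.1 | C=C(C)[C@@H]1CC[C@](C)(O)[C@H](Br)CC[C@@]2(C)[C@H](Cc3cc(ccc3O)C(=O)O1)C(C)=CC[C@@H]2Br | target

Total step count: 25. Longest linear sequence: 17 steps (steps 1–3, 7, 8 and 14–25; the branches through 9 and through 19 are equally long).

Steps most likely to fail

Step 19. The diazoalkane may collapse by 1,2-hydride shift before it is captured by boron, the allylboronic acid may protodeboronate or react between molecules before it closes the ring, or the facial selectivity at C6 may be poor. The fallback sets out from 25 and returns at 31, building the two bonds one after the other. Wittig methylenation of the C3 ketone (Ph3P=CH2, THF, −78 to 0 °C) gives the 1,1-disubstituted alkene F1. Ley–Griffith oxidation of the primary alcohol gives the aldehyde F2. Brown allylation with (+)-B-allyldiisopinocampheylborane (from (−)-α-pinene; Et2O, −78 °C, ethanolamine work-up) forms the C5–C6 bond and should set the (6R) carbinol by reagent control, giving the homoallylic alcohol F3. Ring-closing metathesis of the allyl group with the C3 isopropenyl group (second-generation Hoveyda–Grubbs catalyst, CH2Cl2, 40 °C) then closes C3=C4 and gives 31.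

Step 21. E2 elimination toward the conjugated diene or a 1,2-methyl shift may outrun SN2 displacement at the neopentyl-type C6 during the heated one-flask activation. The fallback sets out from 32 and returns at 33 by a stepwise substitution through an isolated, much better leaving group. Chloromethanesulfonyl chloride and pyridine at 0 °C give the C6 chloromethanesulfonate F4, which is then displaced with inversion by LiBr in DMF at or below room temperature, so that a non-basic bromide source acts on a preformed sulfonate instead of a hot oxyphosphonium salt.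

Step 8. Enantio- or diastereocontrol may be insufficient, or the rearrangement of the hindered boron ketene acetal may stall over the long reaction time with partial loss of the silyl ethers. The fallback sets out from 10 and returns at 12 by resolution instead of asymmetric induction. A classical Ireland–Claisen rearrangement (LDA, THF, −78 °C; Me3SiCl, Et3N; warm to rt) passes through the E(O) trimethylsilyl ketene acetal F5 and, through the same chair transition state, gives the racemic acid F6 with the correct relative configuration. Crystallisation with the enantiomer of 1-phenylethylamine that precipitates 12 gives the diastereomerically pure salt F7, and mild acidification with aqueous citric acid returns 12.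

Further compounds
F1 | step 19 | hydroxy alkene: 25 with C(CH3)=CH2 in place of the C3 ketone | C=C(C)[C@@H](O[Si](C)(C)C(C)(C)C)CC[C@]1(C)O[C@H]1CC[C@@](CO)(C)[C@H](Cc2cc(ccc2O[Si](C(C)C)(C(C)C)C(C)C)C(=O)OC)C(C)=C
F2 | step 19 | aldehyde: F1 with CHO (C6) in place of CH2OH | C=C(C)[C@@H](O[Si](C)(C)C(C)(C)C)CC[C@]1(C)O[C@H]1CC[C@@](C=O)(C)[C@H](Cc2cc(ccc2O[Si](C(C)C)(C(C)C)C(C)C)C(=O)OC)C(C)=C
F3 | step 19 | (6R)-homoallylic alcohol: allyl group added to the aldehyde of F2 | C=C(C)[C@@H](O[Si](C)(C)C(C)(C)C)CC[C@]1(C)O[C@H]1CC[C@@]([C@H](O)CC=C)(C)[C@H](Cc2cc(ccc2O[Si](C(C)C)(C(C)C)C(C)C)C(=O)OC)C(C)=C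
F4 | step 21 | C6 chloromethanesulfonate of 32 | C=C(C)[C@@H](O[Si](C)(C)C(C)(C)C)CC[C@](C)(O)[C@H](Br)CC[C@@]2(C)[C@H](Cc3cc(ccc3O[Si](C(C)C)(C(C)C)C(C)C)C(=O)OC)C(C)=CC[C@H]2OS(=O)(=O)CCl
F5 | step 8 | trimethylsilyl ketene acetal of 10 (E(O) geometry) | COC(=O)c1ccc(O[Si](C(C)C)(C(C)C)C(C)C)c(C/C=C(\OC/C=C(\C)CO[Si](CC)(CC)CC)O[Si](C)(C)C)c1
F6 | step 8 | racemic acid: 1:1 mixture of 12 and its enantiomer | C=C[C@@](CO[Si](CC)(CC)CC)(C)[C@H](Cc1cc(ccc1O[Si](C(C)C)(C(C)C)C(C)C)C(=O)OC)C(=O)O.C=C[C@](CO[Si](CC)(CC)CC)(C)[C@@H](Cc1cc(ccc1O[Si](C(C)C)(C(C)C)C(C)C)C(=O)OC)C(=O)O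
F7 | step 8 | 1-phenylethylammonium salt of 12 (one amine enantiomer, its stereocentre left unspecified in the SMILES) | C=C[C@@](CO[Si](CC)(CC)CC)(C)[C@H](Cc1cc(ccc1O[Si](C(C)C)(C(C)C)C(C)C)C(=O)OC)C(=O)[O-].CC([NH3+])c1ccccc1
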